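- Dusk read 0.112 M of target at the end against 0.0669 M in dawn, so more target, but it took 3.95 times the substrate, and my next run had to be charged with that cost in mind.

| setting | dawn | dusk | elm | alder | larch | birch | maple |
|---|---|---|---|---|---|---|---|
| substrate | 0.19 M | 0.75 M | 0.20 M | 0.40 M | 0.80 M | 1.5 M | 3.0 M |
| reagent | 0.19 M | 0.19 M | 0.190 M | 0.190 M | 0.190 M | 0.190 M | 0.190 M |
| free catalyst | 2.8 mM | 2.8 mM | 2.8 mM | 2.8 mM | 2.8 mM | 2.8 mM | 2.8 mM |
| remark | run made earlier | run made earlier |  |  |  |  |  |
| time |  |  | 4.0 h | 4.0 h | 4.0 h | 4.0 h | 4.0 h |

- dawn (time / h: target / %, substrate / %): 0.333: 13.0, 83.2; 0.667: 19.0, 67.9; 1.00: 22.4, 57.1; 2.00: 35.7, 34.0; 4.00: 35.2, 31.6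
- dusk (time / h: target / %, substrate / %): 0.833: 14.1, 80.0; 1.50: 13.6, 80.4; 2.50: 15.0, 77.3; 3.00: 15.7, 79.3; 4.00: 14.9, 79.9

(scatter of a reading: 1 percentage point)

- the numbers in the tables scatter with a standard deviation of 1 percentage point
- "hardly changes" means that all values lie within two and a half points (for a concentration: within two and a half percent of the largest)

- [target] at the end for elm, alder, larch, birch, maple, in this order
- how the row runs (rises all the way / hardly changes / falls, then rises / rises, then falls / falls all the way)

- At 4.00 h the readings put the substrate lost to something other than target at 0.0631 M in dawn and 0.0390 M in dusk.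
- Target plus 2 times this missing substrate came to 0.193 M in dawn and 0.190 M in dusk, against 0.190 M of reagent charged. I therefore read the reagent as the limiting reagent, with the missing material costing two reagents.
- I kept one ratio, which I called the split: missing substrate per target kept, the two rates summed over the run, so that time drops out. It read 0.943 in dawn and 0.349 in dusk, each through a scatter of 1 percentage point per reading.
- By that balance, the end target is the reagent charge divided by one plus 2 times the split.
- For larch, which stands beside dusk, I took dusk's split and reckoned 0.112 M. For maple, I assumed the split would fall by the same factor as from dawn to dusk, and reckoned 0.151 M.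
- So maple would use 3.75 times larch's substrate for 1.35 times the target. I decided to charge larch and leave maple.
- The forecast gave 0.071 M, 0.095 M, 0.107 M, 0.111 M and 0.113 M, with the shape "rises all the way", on the ground that “With more substrate, over-reaction fades and target approaches the limit”. Its maple value lies below mine.

    reagent + free catalyst → catalyst intermediate A (k = 74.0 /M/min)
    substrate + catalyst intermediate B ⇌ catalyst intermediate C (K = 2.50 /M, k = 32.0 /M/min)
    reagent + target → over-reaction product (k = 0.210 /M/min)
    catalyst intermediate C ⇌ free catalyst + target (K = 2.30 M, k = 36.0 /min)
    catalyst intermediate A ⇌ catalyst intermediate B (K = 0.210, k = 5.70 /min)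

- The flasks gave 0.0729 M, 0.101 M, 0.119 M, 0.129 M and 0.135 M, with the shape "rises all the way". Maple ended with 94.6% of its substrate left and 0% of its reagent. The split, read as 0.349 in dusk, comes to 0.298 in larch and 0.204 in maple, where 3.75 times larch's substrate gave 1.13 times its target. In elm the split comes to 0.803, and over-reaction product stood at 28.9% of the substrate charged.

(The numbers in the tables come from a simulation with made-up constants.)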